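**Strategy.** Everything rests on disconnecting the C4–C5 bond of the cyclopentenone ring (C1 carbonyl, C2 pentenyl, C3 ester chain, C4 carbinol, C5 CHBr). The O=C1–C2=C3–C4(OH)–C5(Br) array is the signature of a Piancatelli-type 4π-conrotatory closure: under a chiral Brønsted acid the bromo-enol of the acyclic (Z)-bromoacetyl enal 15 adds to its cis-aldehyde, closing the ring and setting both stereocentres, trans, in one isomerisation. Compound 15 already carries the tetrasubstituted C2=C3 olefin with both side chains; it comes from anti-carbomagnesiation–iodination of an enynol, oxidation and Stille coupling–bromination.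

Key step: step 7

Remarks on the chemistry:
- Ring numbering used throughout: C1 = C=O, C2 = pentenyl-bearing, C3 = ester-chain-bearing, C4 = CH(OH), C5 = CHBr. The target is (4R,5S), trans. In its systematic name the same centres appear as 5R (OH) and 4S (Br).
- Compounds 1, 3, 5 and 13 are taken as commercial.
- TRIP = 3,3'-bis(2,4,6-triisopropylphenyl)-1,1'-binaphthyl-2,2'-diyl hydrogen phosphate. Which antipode of this acid gives (4R,5S) cannot be predicted with confidence. The first run would settle this, and the route is written for the antipode that delivers the target.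

**Step 1**
Reactants: 1 (Z)-pent-2-en-1-ol
Product: 2 (Z)-1-bromopent-2-ene
Conditions: PBr3 (0.4 equiv), pyridine (cat.), Et2O, −20 to 0 °C
Reagents that add atoms: phosphorus tribromide, BrP(Br)Br
Why: PBr3 bromination of a primary allylic alcohol is an SN2 displacement that, kept cold, should retain the (Z)-olefin and keep allylic transposition minor.

**Step 2**
Reactants: 2 (Z)-1-bromopent-2-ene; 3 prop-2-yn-1-ol
Product: 4 (Z)-oct-5-en-2-yn-1-ol
Conditions: CuI (10 mol%), K2CO3, DMF, 0 °C to rt
Reagents that add atoms: none
Why: Copper-catalysed allylation of a terminal alkyne: the alkynylcopper formed from 3 and CuI should displace the primary allylic bromide directly, giving the skipped enyne with the (Z)-geometry untouched and the free hydroxyl tolerated.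

**Step 3**
Reactants: 5 8-bromooctanenitrile
Product: 7 trimethyl ortho-8-bromooctanoate (8-bromo-1,1,1-trimethoxyoctane), via imidate hydrochloride 6 (not isolated)
Conditions: HCl (g), MeOH (1.1 equiv), Et2O, 0 °C; then MeOH (excess), hexane, rt
Reagents that add atoms: methanol, CO
Why: Pinner reaction: HCl/MeOH converts the nitrile into the imidate hydrochloride, whose methanolysis gives the orthoester, a carboxyl mask inert to Grignard formation.

**Step 4**
Reactants: 4 (Z)-oct-5-en-2-yn-1-ol; 7 8-bromo-1,1,1-trimethoxyoctane
Product: 11 methyl (9Z,12Z)-9-(hydroxymethyl)-10-iodopentadeca-9,12-dienoate, via Grignard reagent 8 (not isolated), via magnesium chelate 9 (not isolated), via orthoester iodoalkenol 10 (not isolated)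
Conditions: 7, Mg, THF, 35 °C (gives 8); 4, i-PrMgCl (1.0 equiv), THF, 0 °C; then 8 (1.8 equiv), CuI (10 mol%), 0 °C to rt; I2, THF, −40 to 0 °C; aq. NH4Cl, then 5% aq. citric acid, rt
Reagents that add atoms: iodine, II; water, O
Why: Copper-catalysed anti-carbomagnesiation of a propargylic alcohol: the magnesium alkoxide directs the alkyl group to the carbinol-side alkyne carbon and magnesium to the distal one in a five-membered chelate, so iodinolysis should give the tetrasubstituted (Z)-iodoalkene with iodine cis to CH2OH and the two chains cis, and the mildly acidic work-up unmasks the methyl ester.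

**Step 5**
Reactants: 11 methyl (9Z,12Z)-9-(hydroxymethyl)-10-iodopentadeca-9,12-dienoate
Product: 12 methyl (9Z,12Z)-9-formyl-10-iodopentadeca-9,12-dienoate
Conditions: Dess–Martin periodinane (1.2 equiv), NaHCO3, CH2Cl2, 0 °C to rt
Reagents that add atoms: none
Why: Buffered Dess–Martin oxidation of the primary allylic alcohol should give the β-iodoenal without touching the vinyl iodide, the ester or the skipped olefin and without E/Z leakage.

**Step 6**
Reactants: 12 methyl (9Z,12Z)-9-formyl-10-iodopentadeca-9,12-dienoate; 13 tributyl(1-ethoxyvinyl)stannane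
Product: 15 methyl (9Z,12Z)-10-(2-bromoacetyl)-9-formylpentadeca-9,12-dienoate, via ethoxydienal 14 (not isolated)
Conditions: Pd(PPh3)4 (5 mol%), CuI (10 mol%), DMF, 50 °C; then THF/H2O 9:1, NaHCO3, NBS (1.05 equiv), −10 °C
Reagents that add atoms: N-bromosuccinimide, O=C1CCC(=O)N1Br; water, O
Why: Stille coupling of the activated β-iodoenal proceeds with retention of olefin geometry, and the electron-rich enol ether of 14 should then be brominated by NBS in wet THF far faster than the isolated (Z)-olefin, the hemiketal collapsing to the bromomethyl ketone (enol ether bromination–hydrolysis).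

**Step 7**
Reactants: 15 methyl (9Z,12Z)-10-(2-bromoacetyl)-9-formylpentadeca-9,12-dienoate
Product: 16 methyl 8-[(4S,5R)-4-bromo-5-hydroxy-3-oxo-2-[(Z)-pent-2-en-1-yl]cyclopent-1-en-1-yl]octanoate
Conditions: TRIP (10 mol%; antipode chosen to give 16), 4 Å MS, toluene, 0 °C to rt
Reagents that add atoms: none
Why: Proposed new method: the chiral phosphoric acid is expected to enolise the bromomethyl ketone of 15 and protonate the cis-disposed aldehyde within one hydrogen-bonded ion pair, giving a 1-bromo-2,5-dihydroxypentadienyl cation that closes by thermal 4π-conrotatory electrocyclisation between the CHBr and CHOH termini; the closest known reaction types are the terminal step of the Piancatelli rearrangement, its chiral-phosphoric-acid-catalysed aza variant and Brønsted-acid-catalysed enantioselective Nazarov cyclisations. The five-membered ring closes in what is formally a 5-(enolendo)-exo-trig aldol, disfavoured as an in-plane enolate attack but allowed here because the conjugated O–C1–C2=C3–C4 array lets the termini rotate into overlap as in an iso-Nazarov closure. The trans relation of C4–OH and C5–Br follows from conrotation of the cation with both heteroatom substituents outward, and any cis isomer should be corrected by enolisation at C5 toward the more stable trans bromohydrin. The absolute sense of conrotation, hence (4R,5S), is to be controlled by the chiral phosphate counter-anion bound to the two OH groups of the cation. The step needs enolisation toward CH2Br only, which the substrate secures because the ketone has no other α-hydrogen, and it needs the fixed (Z)-geometry of C2=C3, which holds enol and aldehyde within bonding distance. The acidic, base-free medium keeps the trans-bromohydrin from closing to an epoxide and leaves the skipped (Z)-olefin in place.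

**Compound list**

1 | (Z)-pent-2-en-1-ol | CC/C=C\CO | starting material
2 | (Z)-1-bromopent-2-ene | CC/C=C\CBr | intermediate
3 | prop-2-yn-1-ol | C#CCO | starting material
4 | (Z)-oct-5-en-2-yn-1-ol | CC/C=C\CC#CCO | intermediate
5 | 8-bromooctanenitrile | N#CCCCCCCCBr | starting material
6 | methyl 8-bromooctanimidate hydrochloride | COC(=[NH2+])CCCCCCCBr.[Cl-] | intermediate (not isolated)
7 | 8-bromo-1,1,1-trimethoxyoctane | COC(OC)(OC)CCCCCCCBr | intermediate
8 | (8,8,8-trimethoxyoctyl)magnesium bromide | COC(OC)(OC)CCCCCCC[Mg]Br | intermediate (not isolated)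
9 | 3-[(Z)-pent-2-en-1-yl]-4-(8,8,8-trimethoxyoctyl)-2,5-dihydro-1,2-oxamagnesole | CC/C=C\CC1=C(CCCCCCCC(OC)(OC)OC)CO[Mg]1 | intermediate (not isolated)
10 | (2Z,5Z)-3-iodo-2-(8,8,8-trimethoxyoctyl)octa-2,5-dien-1-ol | COC(OC)(OC)CCCCCCC/C(CO)=C(/I)C/C=C\CC | intermediate (not isolated)
11 | methyl (9Z,12Z)-9-(hydroxymethyl)-10-iodopentadeca-9,12-dienoate | COC(=O)CCCCCCC/C(CO)=C(/I)C/C=C\CC | intermediate
12 | methyl (9Z,12Z)-9-formyl-10-iodopentadeca-9,12-dienoate | COC(=O)CCCCCCC/C(C=O)=C(/I)C/C=C\CC | intermediate
13 | tributyl(1-ethoxyvinyl)stannane | CCCC[Sn](CCCC)(CCCC)C(=C)OCC | starting material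
14 | methyl (9Z,12Z)-10-(1-ethoxyvinyl)-9-formylpentadeca-9,12-dienoate | COC(=O)CCCCCCC/C(C=O)=C(/C(=C)OCC)C/C=C\CC | intermediate (not isolated)
15 | methyl (9Z,12Z)-10-(2-bromoacetyl)-9-formylpentadeca-9,12-dienoate | COC(=O)CCCCCCC/C(C=O)=C(/C(=O)CBr)C/C=C\CC | intermediate
16 | methyl 8-[(4S,5R)-4-bromo-5-hydroxy-3-oxo-2-[(Z)-pent-2-en-1-yl]cyclopent-1-en-1-yl]octanoate | CC/C=C\CC1=C(CCCCCCCC(=O)OC)[C@@H](O)[C@H](Br)C1=O | target

**Totals.** Total step count: 7. Longest linear sequence: 6 steps (steps 1, 2, 4, 5, 6, 7); step 3 is a one-step side branch.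

**Steps most likely to fail**

1. Step 7 (proposed new method). The conrotation may proceed with poor facial selectivity under the chiral acid, or an uncatalysed or trace-acid background closure may erode the enantiomeric purity. The fallback sets out from 15 and comes back at 16, using known chemistry only. An achiral acid (diphenyl phosphate, 10 mol%, toluene, rt) should close 15 by the same Piancatelli-type pathway to the racemic trans-bromohydrin F1. Kinetic resolution with immobilised Candida antarctica lipase B and vinyl acetate in MTBE should then acylate the (4S,5R)-enantiomer faster, by the empirical size rule for secondary alcohols with the C3 side as the large group. Compound 16 would be recovered as the unreacted alcohol once conversion has passed one half.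

2. Step 4. The acyclic orthoester may ionise or be attacked in the Lewis-acidic Grignard medium, and the carbomagnesiation of the internal alkyne may stall at the mild temperature the orthoester tolerates. The fallback sets out from 4 and comes back at 11. 8-Bromooctanoic acid is esterified with (3-methyloxetan-3-yl)methanol (DCC, DMAP, CH2Cl2) to the oxetanyl ester F2. BF3·OEt2 rearranges it to the bicyclic orthoester 1-(7-bromoheptyl)-4-methyl-2,6,7-trioxabicyclo[2.2.2]octane F3. Its Grignard reagent F4 should tolerate the warmer conditions (CuI, THF/toluene, 60 °C) that the addition to 4 may demand. Iodinolysis gives the bicyclic orthoester iodoalkenol F5, and HCl in methanol converts this orthoester directly into the methyl ester 11.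

3. Step 6. NBS may attack the skipped (Z)-olefin or a 2H-pyran valence isomer of 14 in competition with the enol ether, and the bromoketo-enal may close prematurely, without the chiral acid, during the aqueous stage. The fallback sets out from 14 (isolated after the Stille stage on triethylamine-deactivated silica) and comes back at 16. It postpones bromination until after ring closure, and its closure stage rests on the same unproven chiral-acid method as step 7. Wet oxalic acid on silica gel hydrolyses the enol ether to the methyl ketone F6. The chiral acid of step 7, in whichever antipode delivers the (S)-alcohol, should close F6 in the same conrotatory manner to the hydroxycyclopentenone F7. TMSOTf/Et3N (CH2Cl2, −78 °C) gives the bis-silyl dienol ether F8. NBS in THF at −78 °C should brominate C5 anti to the C4 silyloxy group to give the silyl ether F9, and dilute aqueous citric acid frees 16.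

**Further compounds**

F1 | step 7 | racemic trans-bromohydrin (1:1 mixture of 16 and its enantiomer) | CC/C=C\CC1=C(CCCCCCCC(=O)OC)[C@@H](O)[C@H](Br)C1=O.CC/C=C\CC1=C(CCCCCCCC(=O)OC)[C@H](O)[C@@H](Br)C1=O
F2 | step 4 | (3-methyloxetan-3-yl)methyl 8-bromooctanoate | CC1(COC(=O)CCCCCCCBr)COC1
F3 | step 4 | 1-(7-bromoheptyl)-4-methyl-2,6,7-trioxabicyclo[2.2.2]octane | CC12COC(CCCCCCCBr)(OC1)OC2
F4 | step 4 | [7-(4-methyl-2,6,7-trioxabicyclo[2.2.2]octan-1-yl)heptyl]magnesium bromide | CC12COC(CCCCCCC[Mg]Br)(OC1)OC2
F5 | step 4 | (2Z,5Z)-3-iodo-2-[7-(4-methyl-2,6,7-trioxabicyclo[2.2.2]octan-1-yl)heptyl]octa-2,5-dien-1-ol | CC12COC(CCCCCCC/C(CO)=C(/I)C/C=C\CC)(OC1)OC2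
F6 | step 6 | methyl (9Z,12Z)-10-acetyl-9-formylpentadeca-9,12-dienoate | COC(=O)CCCCCCC/C(C=O)=C(/C(C)=O)C/C=C\CC
F7 | step 6 | methyl 8-[(5S)-5-hydroxy-3-oxo-2-[(Z)-pent-2-en-1-yl]cyclopent-1-en-1-yl]octanoate | CC/C=C\CC1=C(CCCCCCCC(=O)OC)[C@@H](O)CC1=O
F8 | step 6 | methyl 8-[(5S)-2-[(Z)-pent-2-en-1-yl]-3,5-bis(trimethylsilyloxy)cyclopenta-1,3-dien-1-yl]octanoate | CC/C=C\CC1=C(CCCCCCCC(=O)OC)[C@@H](O[Si](C)(C)C)C=C1O[Si](C)(C)C
F9 | step 6 | trimethylsilyl ether of 16 | CC/C=C\CC1=C(CCCCCCCC(=O)OC)[C@@H](O[Si](C)(C)C)[C@H](Br)C1=O
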